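The plan rests on the C4a=C8a enol-ether double bond (chroman numbering), which belongs to both carbocycle A and dihydropyranone B. C8a can therefore start as an ester carbon that first accepts C4a and then O1. An acyclic 1,5-diketo ester carrying the preset C8 quaternary centre, the lavandulyl centre and a silyl-protected syn-aldol terminus (C2, C3) is folded in one operation. Base closes ring A by Dieckmann acylation, then acid unmasks O1 and closes ring B by cyclodehydration. C5 stays a methylene until afterwards, so only C8a is within reach of O1. Late C5 oxygenation and a catalytic asymmetric cinnamoyl annulation/hydrolysis add the enol and the (R)-phenylpropanoic acid arm.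

Key step: step 12

Assumption: chroman numbering (O1, C2–C4, C4a, C5–C8, C8a) is used for these atoms in every intermediate, enolisable di- and triketones are drawn as one tautomer, and the facial models quoted in steps 5 and 16 are taken to hold for these substrates (auxiliary and catalyst are sold in both mirror-image forms).

Step 1
Reactants: 1 (±)-lavandulol
Product: 2 (S)-lavandulol
Conditions: immobilised Candida antarctica lipase B, vinyl acetate, hexane, 30 °C, run well past half conversion (chiral GC control); chromatography
Reagents that add atoms: none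
Why: Lipase-catalysed kinetic resolution by irreversible transesterification: the enzyme acylates the R alcohol faster, so driving the reaction well beyond half conversion should leave the S alcohol enriched, and this fixes the lavandulyl stereocentre.

Step 2
Reactants: 2 (S)-lavandulol
Product: 3 (S)-lavandulyl iodide [(3S)-3-(iodomethyl)-2,6-dimethylhepta-1,5-diene]
Conditions: PPh3, I2, imidazole, CH2Cl2, 0 °C → rt
Reagents that add atoms: iodine, II
Why: Appel-type iodination is an SN2 displacement at the primary carbinol carbon and touches neither the neighbouring stereocentre nor the alkenes.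

Step 3
Reactants: 3 (S)-lavandulyl iodide; 4 methyl acetoacetate
Product: 5 methyl (4R)-2-acetyl-7-methyl-4-(prop-1-en-2-yl)oct-6-enoate (C2 epimers)
Conditions: NaH, THF–DMF, 0 °C; then 3, 60 °C
Reagents that add atoms: none
Why: Acetoacetic ester alkylation (SN2): the soft, weakly basic sodium enolate should substitute the β-branched primary iodide at carbon rather than eliminate it, and the epimeric α-centre does not matter because step 4 makes it planar.

Step 4
Reactants: 5 α-lavandulyl acetoacetate; 6 L-valine tert-butyl ester
Product: 7 methyl (Z)-3-{[(2S)-1-tert-butoxy-3-methyl-1-oxobutan-2-yl]amino}-2-[(2R)-5-methyl-2-(prop-1-en-2-yl)hex-4-en-1-yl]but-2-enoate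
Conditions: BF3·OEt2 (5 mol %), toluene, reflux, Dean–Stark trap
Reagents that add atoms: none
Why: Acid-catalysed condensation to a β-enamino ester with azeotropic removal of water, in which the N–H···O=C hydrogen bond fixes the Z geometry that the facial control of step 5 relies on.

Step 5
Reactants: 7 Z-enamino ester; 8 prenyl bromide
Product: 10 methyl (2R,4R)-2-acetyl-7-methyl-2-(3-methylbut-2-en-1-yl)-4-(prop-1-en-2-yl)oct-6-enoate, via ketimine 9 (not isolated)
Conditions: LiN(iPr)2 (from iPr2NH and n-BuLi), toluene, −78 °C; HMPA (1 equiv); 8, −78 → −55 °C; then 1 M aq citric acid, THF, rt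
Reagents that add atoms: water, O
Why: Auxiliary-controlled alkylation of a chelated lithio-enamine (aza-enolate alkylation) followed by imine hydrolysis: lithium is held by the enamide nitrogen, the enoate carbonyl and the valine ester carbonyl, HMPA fills the remaining site on the face away from the isopropyl group, and prenyl bromide should therefore reach C8 from the isopropyl side, which with the L-valine ester gives the quaternary centre drawn (R here, S after ring closure because the CIP ranking of C7 and C8a changes).

Step 6
Reactants: 10 quaternary β-keto ester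
Product: 11 methyl (2R,4R)-7-methyl-2-(3-methylbut-2-en-1-yl)-4-(prop-1-en-2-yl)-2-[1-(trimethylsilyloxy)vinyl]oct-6-enoate
Conditions: Me3SiOTf, Et3N, CH2Cl2, 0 °C
Reagents that add atoms: trimethylsilyl triflate, C[Si](C)(C)OS(=O)(=O)C(F)(F)F
Why: Soft enolisation–silylation, in which only the C6 methyl group carries enolisable hydrogens, so a single enol silane can form and the quaternary centre cannot epimerise.

Step 7
Reactants: 12 (S)-4-benzyl-3-propionyloxazolidin-2-one; 13 acetaldehyde
Product: 14 (S)-4-benzyl-3-[(2S,3R)-3-hydroxy-2-methylbutanoyl]oxazolidin-2-one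
Conditions: Bu2BOTf, Et3N, CH2Cl2, −78 → 0 °C; 13, −78 → 0 °C; pH 7 buffer, MeOH, 30 % H2O2, 0 °C
Reagents that add atoms: none
Why: Evans syn aldol: the Z boron enolate reacts through a Zimmerman–Traxler chair on the face left open by the benzyl group, which sets C3 (S) and C2 (R) together as the syn pair.

Step 8
Reactants: 14 syn aldol imide
Product: 15 (2S,3R)-3-hydroxy-N-methoxy-N,2-dimethylbutanamide
Conditions: MeNH(OMe)·HCl, AlMe3, THF, −20 → 0 °C; 0.5 M HCl work-up
Reagents that add atoms: N,O-dimethylhydroxylamine hydrochloride, CNOC.Cl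
Why: Weinreb transamidation with the aluminium amide, which the free β-hydroxyl steers to the exocyclic carbonyl and which releases the auxiliary without touching C3.

Step 9
Reactants: 15 hydroxy Weinreb amide
Product: 16 (2S,3R)-3-(tert-butyldimethylsilyloxy)-N-methoxy-N,2-dimethylbutanamide
Conditions: tBuMe2SiOTf, 2,6-lutidine, CH2Cl2, 0 °C
Reagents that add atoms: tert-butyldimethylsilyl triflate, CC(C)(C)[Si](C)(C)OS(=O)(=O)C(F)(F)F
Why: Standard O-silylation, chosen because a bulky silyloxy group is a poor leaving group towards β-elimination in base yet is cleaved by HF.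

Step 10
Reactants: 16 silylated Weinreb amide
Product: 17 (4S,5R)-5-(tert-butyldimethylsilyloxy)-4-methylhex-1-en-3-one
Conditions: CH2=CHMgBr, THF, 0 °C; inverse quench into cold 1 M HCl
Reagents that add atoms: vinylmagnesium bromide, C=C[Mg]Br
Why: Weinreb ketone synthesis: the chelated tetrahedral adduct prevents over-addition and shields C3 from enolisation, and the inverse acidic quench keeps the released amine from adding to the enone.

Step 11
Reactants: 11 enol silane; 17 vinyl ketone
Product: 19 methyl (2R,8S,9R)-9-(tert-butyldimethylsilyloxy)-8-methyl-2-[(2R)-5-methyl-2-(prop-1-en-2-yl)hex-4-en-1-yl]-2-(3-methylbut-2-en-1-yl)-3,7-dioxodecanoate, via C4 enol silane 18 (not isolated)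
Conditions: Sc(OTf)3 (10 mol %), CH2Cl2, −78 → −20 °C; then 1 M HCl, THF, 0 °C
Reagents that add atoms: none
Why: Mukaiyama–Michael addition: the unhindered CH2 terminus of 11 attacks the β-carbon of the Lewis-acid-activated enone to make the C5–C6 bond, silyl transfer gives 18, and brief acid hydrolysis frees the C4 ketone without creating a stereocentre or disturbing the bulky silyl ether.

Step 12
Reactants: 19 open-chain 1,5-diketo ester
Product: 22 (2R,3S,8S)-2,3-dimethyl-8-[(2R)-5-methyl-2-(prop-1-en-2-yl)hex-4-en-1-yl]-8-(3-methylbut-2-en-1-yl)-2,3,5,6-tetrahydro-4H-chromene-4,7(8H)-dione, via silylated enol 20 (not isolated), via hydroxy enol 21 (not isolated)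
Conditions: LiN(SiMe3)2 (1.1 equiv, added to 19), THF, −78 → 0 °C; then 48 % aq HF, MeCN, 0 °C → rt
Reagents that add atoms: none
Why: One equivalent of base gives the mono-enolates of the 1,5-diketone; the C6=C7 enolate is unproductive (its Z geometry holds C5 and C8 trans, which is why excess base and the bis-enolate are avoided) and hands its proton back through a six-membered O7···H–C4a transfer, whereas the C4a enolate adds to the C8a ester, methoxide leaves and at once deprotonates the new C4/C8a β-diketone, so the chelated diketonate of 20 is the sink of this Dieckmann (intramolecular Claisen) condensation. Ring A thus closes in the 6-(enolexo)-exo-trig mode known from the cyclisation of ε-keto esters to 2-acylcyclohexanones, including esters on fully substituted carbons. Aqueous HF then frees the C2 hydroxyl (21), which adds 6-exo-trig to C8a, and loss of water from the hemiketal leaves the C4a=C8a enol ether of ring B, the known acid cyclodehydration of δ-hydroxy β-diketones to 2,3-dihydropyran-4-ones. No stereocentre is created: C8 has no α-hydrogen, the lavandulyl carbon is remote, and because O1 acts only as a nucleophile (its bond to C2 stays intact) and C3 is not enolised, the syn relationship of 19 is carried into the cis-2,3-dimethyl ring. Site selectivity of enolisation is secured by the substrate, since C3 is a hindered methine whose enolate would suffer allylic strain and whose only ring-forming option (aldol on C7) would join two fully substituted carbons, while every other cross-reaction would need a four-membered ring. Ring B can form in one direction only, because with C5 at the methylene level no carbonyl other than C8a lies within six-ring distance of O1.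

Step 13
Reactants: 22 bicyclic dione
Product: 23 (2R,3S,8S)-2,3-dimethyl-8-[(2R)-5-methyl-2-(prop-1-en-2-yl)hex-4-en-1-yl]-8-(3-methylbut-2-en-1-yl)-2,3-dihydro-4H-chromene-4,7(8H)-dione (C5=C6 dienone)
Conditions: LiN(SiMe3)2 (1.05 equiv), THF, −78 °C; then N-tert-butylbenzenesulfinimidoyl chloride, −78 °C
Reagents that add atoms: none
Why: Mukaiyama dehydrogenation: the C7 ketone is enolised at its only α-CH2 (C6) in preference to the hindered C3 methine of the less acidic vinylogous ester, and the sulfur adduct should undergo syn elimination at low temperature to the C5=C6 enone.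

Step 14
Reactants: 23 dienone
Product: 25 (2R,3S,8S)-5-hydroxy-2,3-dimethyl-8-[(2R)-5-methyl-2-(prop-1-en-2-yl)hex-4-en-1-yl]-8-(3-methylbut-2-en-1-yl)-2,3,5,6-tetrahydro-4H-chromene-4,7(8H)-dione (C5 epimers), via C5 boronate 24 (not isolated)
Conditions: CuCl (5 mol %), bis[2-(diphenylphosphino)phenyl] ether (5 mol %), NaOtBu (10 mol %), B2pin2, MeOH, THF, rt; then NaBO3·4H2O, THF–H2O, 0 °C → rt
Reagents that add atoms: bis(pinacolato)diboron, CC1(C)OB(OC1(C)C)B1OC(C)(C)C(C)(C)O1 (boron unit of 24); sodium perborate, [Na+].[Na+].O[B-]1(O)OO[B-](O)(O)OO1 (oxygen at C5 of 25)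
Why: Copper-catalysed conjugate borylation followed by C–B oxidation: the borylcopper species should add 1,4 to the disubstituted C5=C6 enone rather than 1,6 to the fully substituted, neopentyl C8a and should ignore the isolated alkenes, and the C5 configuration is irrelevant because step 15 removes it.

Step 15
Reactants: 25 β-hydroxy ketone
Product: 26 (2R,3S,8S)-5-hydroxy-2,3-dimethyl-8-[(2R)-5-methyl-2-(prop-1-en-2-yl)hex-4-en-1-yl]-8-(3-methylbut-2-en-1-yl)-2,3-dihydro-4H-chromene-4,7(8H)-dione (enol of the 4,5,7-trione)
Conditions: 2-iodoxybenzoic acid (IBX), EtOAc, 75 °C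
Reagents that add atoms: none
Why: IBX oxidation of a β-hydroxy ketone to the β-diketone, a neutral method that spares alkenes and C3 and whose product is stabilised as the hydrogen-bonded C5 enol.

Step 16
Reactants: 26 enolic β-diketone; 27 (E)-cinnamic anhydride
Product: 28 O5 enol lactone of the target [(4R)-4-phenyl-3,4-dihydropyran-2-one ring fused across C5–C6; C2 R, C3 S, C8 S and lavandulyl R unchanged]
Conditions: (2S,3R)-3-isopropyl-2-phenyl-3,4-dihydro-2H-benzo[4,5]thiazolo[3,2-a]pyrimidine (HyperBTM, 10 mol %), iPr2NEt, CH2Cl2, 0 °C → rt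
Reagents that add atoms: none
Why: Isothiourea-catalysed Michael addition–lactonisation through an α,β-unsaturated acyl ammonium ion: a 1,5 S···O contact holds the cinnamoyl unit planar and s-cis, the pseudo-axial C2 phenyl group of the catalyst covers one face, and C6 of the enolate of 26 should add to the open face of the β-carbon to set the benzylic centre as R before the neighbouring enolate oxygen (drawn as O5; closure on O7 would converge in step 17) releases the catalyst.

Step 17
Reactants: 28 enol lactone
Product: 29 (3R)-3-[(2R,3S,8S)-5-hydroxy-2,3-dimethyl-8-[(2R)-5-methyl-2-(prop-1-en-2-yl)hex-4-en-1-yl]-8-(3-methylbut-2-en-1-yl)-4,7-dioxo-3,4,7,8-tetrahydro-2H-chromen-6-yl]-3-phenylpropanoic acid (CNP0150579.4)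
Conditions: LiOH, THF–H2O, 0 °C; then 1 M HCl to pH 3
Reagents that add atoms: lithium hydroxide, [Li+].[OH-]
Why: Hydrolysis of an activated enol lactone, whose leaving group is a stabilised vinylogous carboxylate; it should open at 0 °C, and the resulting dianion protects C3 from enolisation and the benzylic centre from retro-Michael loss.

Compound list
1 | (±)-lavandulol [5-methyl-2-(prop-1-en-2-yl)hex-4-en-1-ol] | C=C(C)C(CC=C(C)C)CO | starting material
2 | (S)-lavandulol | C=C(C)[C@H](CC=C(C)C)CO | intermediate
3 | (S)-lavandulyl iodide | C=C(C)[C@H](CC=C(C)C)CI | intermediate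
4 | methyl acetoacetate | COC(=O)CC(C)=O | starting material
5 | methyl (4R)-2-acetyl-7-methyl-4-(prop-1-en-2-yl)oct-6-enoate (C2 epimers) | C=C(C)[C@H](CC=C(C)C)CC(C(C)=O)C(=O)OC | intermediate
6 | L-valine tert-butyl ester | CC(C)[C@H](N)C(=O)OC(C)(C)C | starting material
7 | Z-enamino ester of 5 and 6 | C=C(C)[C@H](CC=C(C)C)C/C(C(=O)OC)=C(\C)N[C@@H](C(C)C)C(=O)OC(C)(C)C | intermediate
8 | prenyl bromide | CC(C)=CCBr | starting material
9 | C7 ketimine of 10 with L-valine tert-butyl ester | C=C(C)[C@H](CC=C(C)C)C[C@](C(=O)OC)(CC=C(C)C)C(C)=N[C@@H](C(C)C)C(=O)OC(C)(C)C | intermediate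
10 | methyl (2R,4R)-2-acetyl-7-methyl-2-(3-methylbut-2-en-1-yl)-4-(prop-1-en-2-yl)oct-6-enoate | C=C(C)[C@H](CC=C(C)C)C[C@](C(=O)OC)(CC=C(C)C)C(C)=O | intermediate
11 | trimethylsilyl enol ether of 10 (C6=C7) | C=C(C)[C@H](CC=C(C)C)C[C@](C(=O)OC)(CC=C(C)C)C(=C)O[Si](C)(C)C | intermediate
12 | (S)-4-benzyl-3-propionyloxazolidin-2-one | CCC(=O)N1[C@@H](Cc2ccccc2)COC1=O | starting material
13 | acetaldehyde | CC=O | starting material
14 | (S)-4-benzyl-3-[(2S,3R)-3-hydroxy-2-methylbutanoyl]oxazolidin-2-one | O=C([C@@H](C)[C@@H](C)O)N1[C@@H](Cc2ccccc2)COC1=O | intermediate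
15 | (2S,3R)-3-hydroxy-N-methoxy-N,2-dimethylbutanamide | CON(C)C(=O)[C@@H](C)[C@@H](C)O | intermediate
16 | (2S,3R)-3-(tert-butyldimethylsilyloxy)-N-methoxy-N,2-dimethylbutanamide | CON(C)C(=O)[C@@H](C)[C@@H](C)O[Si](C)(C)C(C)(C)C | intermediate
17 | (4S,5R)-5-(tert-butyldimethylsilyloxy)-4-methylhex-1-en-3-one | C=CC(=O)[C@@H](C)[C@@H](C)O[Si](C)(C)C(C)(C)C | intermediate
18 | C4=C4a trimethylsilyl enol ether of 19 | C=C(C)[C@H](CC=C(C)C)C[C@](C(=O)OC)(CC=C(C)C)C(=O)CCC=C(O[Si](C)(C)C)[C@@H](C)[C@@H](C)O[Si](C)(C)C(C)(C)C | intermediate
19 | methyl (2R,8S,9R)-9-(tert-butyldimethylsilyloxy)-8-methyl-2-[(2R)-5-methyl-2-(prop-1-en-2-yl)hex-4-en-1-yl]-2-(3-methylbut-2-en-1-yl)-3,7-dioxodecanoate | C=C(C)[C@H](CC=C(C)C)C[C@](C(=O)OC)(CC=C(C)C)C(=O)CCCC(=O)[C@@H](C)[C@@H](C)O[Si](C)(C)C(C)(C)C | intermediate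
20 | ring A triketone (C8a enol form, C8 S) with the (2S,3R)-3-(tert-butyldimethylsilyloxy)-2-methylbutanoyl group on C4a | C=C(C)[C@H](CC=C(C)C)C[C@]1(CC=C(C)C)C(=O)CCC(C(=O)[C@@H](C)[C@@H](C)O[Si](C)(C)C(C)(C)C)=C1O | intermediate
21 | desilylated 20 with free C2 hydroxyl | C=C(C)[C@H](CC=C(C)C)C[C@]1(CC=C(C)C)C(=O)CCC(C(=O)[C@@H](C)[C@@H](C)O)=C1O | intermediate
22 | (2R,3S,8S)-8-lavandulyl-8-prenyl-cis-2,3-dimethyl-2,3,5,6-tetrahydro-4H-chromene-4,7(8H)-dione | C=C(C)[C@H](CC=C(C)C)C[C@]1(CC=C(C)C)C(=O)CCC2=C1O[C@H](C)[C@H](C)C2=O | intermediate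
23 | C5=C6 dienone of 22 | C=C(C)[C@H](CC=C(C)C)C[C@]1(CC=C(C)C)C(=O)C=CC2=C1O[C@H](C)[C@H](C)C2=O | intermediate
24 | C5 pinacol boronate (C5 epimers) | C=C(C)[C@H](CC=C(C)C)C[C@]1(CC=C(C)C)C(=O)CC(B3OC(C)(C)C(C)(C)O3)C2=C1O[C@H](C)[C@H](C)C2=O | intermediate
25 | C5 alcohol (C5 epimers) | C=C(C)[C@H](CC=C(C)C)C[C@]1(CC=C(C)C)C(=O)CC(O)C2=C1O[C@H](C)[C@H](C)C2=O | intermediate
26 | 5-hydroxy-4,7-dione (enolic β-diketone, C6–H) | C=C(C)[C@H](CC=C(C)C)C[C@]1(CC=C(C)C)C(=O)C=C(O)C2=C1O[C@H](C)[C@H](C)C2=O | intermediate
27 | (E)-cinnamic anhydride | O=C(/C=C/c1ccccc1)OC(=O)/C=C/c1ccccc1 | starting material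
28 | O5 enol lactone, benzylic carbon R | C=C(C)[C@H](CC=C(C)C)C[C@]1(CC=C(C)C)C(=O)C3=C(OC(=O)C[C@@H]3c4ccccc4)C2=C1O[C@H](C)[C@H](C)C2=O | intermediate
29 | CNP0150579.4 | C=C(C)[C@H](CC=C(C)C)C[C@]1(CC=C(C)C)C(=O)C([C@H](CC(=O)O)c2ccccc2)=C(O)C2=C1O[C@H](C)[C@H](C)C2=O | target

Total step count: 17. Longest linear sequence: 13 (steps 1–6 and 11–17).

Steps most likely to fail

1. Step 12. Proton shuffling among the enolates of the 1,5-diketone may outrun attack on the neopentyl ester. Enolisation could then reach C3, with loss of the silyloxy group by β-elimination or epimerisation. The fallback sets out from 18 and changes how the nucleophile is made.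
 - Step 11 is worked up without water (Et3N quench, filtration through deactivated silica), so the enol silane 18 is isolated.
 - Anhydrous fluoride (tetrabutylammonium difluorotriphenylsilicate, THF, −78 → 0 °C) then releases the enolate at C4a only, with no external base present.
 - Ring closure comes back to the route at 20, which is treated with aqueous HF as before to reach 22. No compound outside the list arises (F0).

2. Step 5. Facial selectivity may erode because the lavandulyl methylene is much larger than the substituents for which the chelate model is established, or C-alkylation may stay incomplete. The fallback sets out from 5 and replaces the auxiliary by a temporary carbinol stereocentre.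
 - A Prelog-selective ketoreductase (NADP+, iPrOH, buffer, 30 °C) should reduce the methyl ketone to the (3S)-hydroxy ester F1, whatever the configuration at C2.
 - Fráter–Seebach alkylation follows (LiN(iPr)2, 2.2 equiv, THF, −78 → −20 °C, then 8). The electrophile enters the chelated dianion anti to the carbinol methyl group, which should give the quaternary hydroxy ester F2.
 - Dess–Martin oxidation comes back to the route at 10.

3. Step 16. The acidic enol may be O-acylated without going on to conjugate addition, or the facial bias may be weak with this bulky nucleophile. The fallback sets out from 26 and uses iminium instead of acyl ammonium activation.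
 - (E)-Cinnamaldehyde and (R)-α,α-diphenylprolinol trimethylsilyl ether (20 mol %) are used in CH2Cl2 at rt. The silyloxydiphenylmethyl group shields one face of the E-iminium ion, so C6 should add to the open face and ring closure gives the lactol F3 with the benzylic carbon R.
 - Oxidation of the lactol with Dess–Martin periodinane comes back to the route at 28.

Further compounds
F0 | step 12 | none | none
F1 | step 5 | methyl (4R)-2-[(1S)-1-hydroxyethyl]-7-methyl-4-(prop-1-en-2-yl)oct-6-enoate (C2 epimers) | C=C(C)[C@H](CC=C(C)C)CC([C@H](C)O)C(=O)OC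
F2 | step 5 | methyl (2R,4R)-2-[(1S)-1-hydroxyethyl]-7-methyl-2-(3-methylbut-2-en-1-yl)-4-(prop-1-en-2-yl)oct-6-enoate | C=C(C)[C@H](CC=C(C)C)C[C@](C(=O)OC)(CC=C(C)C)[C@H](C)O
F3 | step 16 | O5 lactol corresponding to 28 (anomers, benzylic carbon R) | C=C(C)[C@H](CC=C(C)C)C[C@]1(CC=C(C)C)C(=O)C3=C(OC(O)C[C@@H]3c4ccccc4)C2=C1O[C@H](C)[C@H](C)C2=O
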